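**Retrosynthetic overview**
- Target acid ⇐ its potassium/tetrabutylammonium salt (protonation) ⇐ 5,7-di-O-benzyl-protected 3-O-sulfate (hydrogenolysis).
- C3–OSO3⁻ bond ⇐ new step: C3-metalation of 5,7-di-O-benzylacacetin, then O-sulfate transfer from peroxydisulfate (forms the C3–O bond with the sulfate already attached).
- Pyranone C ring (O1–C2 bond) ⇐ I2/DMSO oxidative cyclisation of a 2'-hydroxychalcone.
- Chalcone ⇐ Claisen–Schmidt condensation of 4,6-di-O-benzylphloroacetophenone with p-anisaldehyde.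
- Ring order: A and B rings are bought; the C ring is the only ring formed (step 3); C3–O sulfation comes after it.

Assumption: the target has no stereocentre (it is achiral), so no stereocontrol is needed; it is delivered as the free hydrogen sulfate drawn.

**Step 1**
Reactants: 1 1-(2,4,6-trihydroxyphenyl)ethan-1-one (phloroacetophenone)
Product: 2 1-[2,4-bis(benzyloxy)-6-hydroxyphenyl]ethan-1-one
Conditions: BnBr (2.1 equiv), K2CO3 (2.2 equiv), DMF, 0 °C → rt, 12 h
Reagents that add atoms: benzyl bromide, BrCc1ccccc1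
Why: Williamson etherification (SN2) in which the 4-OH and one ortho-OH are benzylated while the remaining ortho-OH, hydrogen-bonded to the acetyl C=O, is too weakly nucleophilic to react under mild base.

**Step 2**
Reactants: 2 1-[2,4-bis(benzyloxy)-6-hydroxyphenyl]ethan-1-one; 3 4-methoxybenzaldehyde
Product: 4 (E)-1-[2,4-bis(benzyloxy)-6-hydroxyphenyl]-3-(4-methoxyphenyl)prop-2-en-1-one
Conditions: KOH (50% aq, 10 equiv), EtOH, rt, 48 h; then 1 M HCl to pH 3
Reagents that add atoms: none
Why: Claisen–Schmidt aldol condensation of the methyl ketone with a non-enolisable aldehyde, E1cB dehydration giving the conjugated E-enone under thermodynamic control; benzyl ethers are inert to aqueous base.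

**Step 3**
Reactants: 4 (E)-1-[2,4-bis(benzyloxy)-6-hydroxyphenyl]-3-(4-methoxyphenyl)prop-2-en-1-one
Product: 5 5,7-bis(benzyloxy)-2-(4-methoxyphenyl)-4H-chromen-4-one
Conditions: I2 (10 mol %), DMSO, 130 °C, 2 h; aq Na2S2O3 work-up
Reagents that add atoms: none
Why: Iodine/DMSO oxidative cyclisation of a 2'-hydroxychalcone (dehydrogenative 6-endo oxa-Michael ring closure, DMSO as terminal oxidant regenerating I2), the standard flavone synthesis; aryl ethers survive.

**Step 4**
Reactants: 5 5,7-bis(benzyloxy)-2-(4-methoxyphenyl)-4H-chromen-4-one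
Product: 8 tetrabutylammonium 5,7-bis(benzyloxy)-2-(4-methoxyphenyl)-4-oxo-4H-chromen-3-yl sulfate, via 3-lithioflavone 6 (not isolated), via 3-bromomagnesioflavone 7 (not isolated)
Conditions: LDA (1.15 equiv), THF, −78 °C, 30 min; MgBr2·OEt2 (1.3 equiv), −78 → −40 °C; cannulate into dry (n-Bu4N)2S2O8 (1.5 equiv), CH2Cl2/THF, −78 → 0 °C; aq Na2SO3/NaHCO3; SiO2 (CH2Cl2–MeOH)
Reagents that add atoms: bis(tetrabutylammonium) peroxydisulfate, CCCC[N+](CCCC)(CCCC)CCCC.CCCC[N+](CCCC)(CCCC)CCCC.[O-]S(=O)(=O)OOS(=O)(=O)[O-] (OSO3⁻ and Bu4N⁺ of 8); lithium diisopropylamide, [Li+].CC(C)[N-]C(C)C (Li of 6 only); magnesium bromide (etherate), Br[Mg]Br (MgBr of 7 only)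
Why: Proposed new method: a "carbanion-Elbs" C–H sulfatoxylation in which LDA removes the only acidic C–H (C3–H, the known C3-lithiation of 5,7-dialkoxyflavones, so regiochemistry is fixed), Li→Mg exchange lowers basicity and single-electron transfer, and the C3–Mg carbanion attacks a peroxide oxygen of S2O8²⁻ (SN2 at O into σ*O–O, sulfate as leaving group) to form the C3–O bond with the sulfate attached; the closest known reactions are the Elbs persulfate oxidation of phenolates to aryl sulfates and the electrophilic oxygenation of aryl/alkenyl Grignard and lithium reagents by peroxides (tert-butyl perbenzoate, bis(trimethylsilyl) peroxide, arenesulfonyl peroxides), whereas sulfate-O transfer from peroxydisulfate to a C(sp2)–metal bond is not yet known.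

**Step 5**
Reactants: 8 tetrabutylammonium 5,7-bis(benzyloxy)-2-(4-methoxyphenyl)-4-oxo-4H-chromen-3-yl sulfate
Product: 10 potassium 5,7-dihydroxy-2-(4-methoxyphenyl)-4-oxo-4H-chromen-3-yl sulfate, via tetrabutylammonium kaempferide 3-O-sulfate 9 (not isolated)
Conditions: H2 (1 atm), 10% Pd/C, THF–MeOH (1:1), rt, 3 h; filter; then KOAc (3 equiv), MeOH, 0 °C, precipitate with Et2O
Reagents that add atoms: potassium acetate, CC(=O)[O-].[K+]
Why: Pd-catalysed hydrogenolysis of both aryl benzyl ethers (sulfate monoester salts and the tetrasubstituted vinylogous-ester C2=C3 are inert at 1 atm), followed by salt metathesis driven by precipitation of the potassium sulfate salt.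

**Step 6**
Reactants: 10 potassium 5,7-dihydroxy-2-(4-methoxyphenyl)-4-oxo-4H-chromen-3-yl sulfate
Product: 11 5,7-dihydroxy-2-(4-methoxyphenyl)-4-oxo-4H-chromen-3-yl hydrogen sulfate (kaempferide 3-O-sulfate)
Conditions: 1 M aq HCl (1.05 equiv), H2O–MeOH, 0 °C; C18 cartridge (0.01 M HCl, H2O, then MeOH); freeze-dry, store at −20 °C
Reagents that add atoms: none
Why: Simple protonation/cation exchange of a strong-acid salt, with K⁺ and Cl⁻ washing through the reversed-phase cartridge while the hydrophobic flavonoid hydrogen sulfate is retained and then eluted, kept cold and brief to avoid acid-catalysed loss of SO3.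

**Compound list**
1 | 1-(2,4,6-trihydroxyphenyl)ethan-1-one | CC(=O)c1c(O)cc(O)cc1O | starting material
2 | 1-[2,4-bis(benzyloxy)-6-hydroxyphenyl]ethan-1-one | CC(=O)c1c(O)cc(OCc2ccccc2)cc1OCc1ccccc1 | intermediate
3 | 4-methoxybenzaldehyde | COc1ccc(C=O)cc1 | starting material
4 | (E)-1-[2,4-bis(benzyloxy)-6-hydroxyphenyl]-3-(4-methoxyphenyl)prop-2-en-1-one | COc1ccc(/C=C/C(=O)c2c(O)cc(OCc3ccccc3)cc2OCc2ccccc2)cc1 | intermediate
5 | 5,7-bis(benzyloxy)-2-(4-methoxyphenyl)-4H-chromen-4-one | COc1ccc(-c2oc3cc(OCc4ccccc4)cc(OCc4ccccc4)c3c(=O)c2)cc1 | intermediate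
6 | [5,7-bis(benzyloxy)-2-(4-methoxyphenyl)-4-oxo-4H-chromen-3-yl]lithium | COc1ccc(-c2oc3cc(OCc4ccccc4)cc(OCc4ccccc4)c3c(=O)c2[Li])cc1 | intermediate
7 | [5,7-bis(benzyloxy)-2-(4-methoxyphenyl)-4-oxo-4H-chromen-3-yl]magnesium bromide | COc1ccc(-c2oc3cc(OCc4ccccc4)cc(OCc4ccccc4)c3c(=O)c2[Mg]Br)cc1 | intermediate
8 | tetrabutylammonium 5,7-bis(benzyloxy)-2-(4-methoxyphenyl)-4-oxo-4H-chromen-3-yl sulfate | COc1ccc(-c2oc3cc(OCc4ccccc4)cc(OCc4ccccc4)c3c(=O)c2OS(=O)(=O)[O-])cc1.CCCC[N+](CCCC)(CCCC)CCCC | intermediate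
9 | tetrabutylammonium 5,7-dihydroxy-2-(4-methoxyphenyl)-4-oxo-4H-chromen-3-yl sulfate | COc1ccc(-c2oc3cc(O)cc(O)c3c(=O)c2OS(=O)(=O)[O-])cc1.CCCC[N+](CCCC)(CCCC)CCCC | intermediate
10 | potassium 5,7-dihydroxy-2-(4-methoxyphenyl)-4-oxo-4H-chromen-3-yl sulfate | COc1ccc(-c2oc3cc(O)cc(O)c3c(=O)c2OS(=O)(=O)[O-])cc1.[K+] | intermediate
11 | 5,7-dihydroxy-2-(4-methoxyphenyl)-4-oxo-4H-chromen-3-yl hydrogen sulfate (kaempferide 3-O-sulfate) | COc1ccc(-c2oc3cc(O)cc(O)c3c(=O)c2OS(=O)(=O)O)cc1 | target

**Totals**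
Total step count: 6. Longest linear sequence: 6 steps (1 → 11).

**Three steps most likely to fail**

Step 4 (the proposed new step). Risks are single-electron oxidation of the organometallic by peroxydisulfate (returning 5 or dimers) and attack of the carbanion on Bu4N⁺. The fallback uses known chemistry, sets out from 5 and comes back at 8. Compound 5 is lithiated as before (LDA, THF, −78 °C, giving 6) and quenched with B(OMe)3 to give dimethyl [5,7-bis(benzyloxy)-2-(4-methoxyphenyl)-4-oxo-4H-chromen-3-yl]boronate F1. F1 is oxidised in the same flask (30% H2O2, AcOH, 0 °C → rt) to 5,7-bis(benzyloxy)-3-hydroxy-2-(4-methoxyphenyl)-4H-chromen-4-one F2. The only free hydroxyl of F2 is then sulfated with DCC/n-Bu4NHSO4 in pyridine (4 °C → rt), which gives 8 directly as its tetrabutylammonium salt.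

Step 3 (I2/DMSO cyclisation). Risks are HI-induced loss of the 5-O-benzyl group and iodination of the electron-rich A ring. The fallback replaces the chalcone route by a Baker–Venkataraman route, sets out from 2 and comes back at 5 (bypassing 4). Compound 2 is acylated with 4-methoxybenzoyl chloride (pyridine, DMAP, rt) to 2-acetyl-3,5-bis(benzyloxy)phenyl 4-methoxybenzoate F3. Base-induced O→C acyl migration (KOH, pyridine, 50 °C) gives 1-[2,4-bis(benzyloxy)-6-hydroxyphenyl]-3-(4-methoxyphenyl)propane-1,3-dione F4. Cyclodehydration (cat. p-TsOH, toluene, reflux) then gives 5 without any oxidant.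

Step 1 (selective double benzylation). Risks are mono/tri-O-benzyl mixtures and C-benzylation of the phloroglucinol ring. The fallback sets out from 1 and comes back at 2. Compound 1 is exhaustively benzylated (BnBr 4 equiv, K2CO3, DMF, 80 °C) to 1-[2,4,6-tris(benzyloxy)phenyl]ethan-1-one F5. One benzyl ether ortho to the acetyl group is then removed by chelation-controlled cleavage with MgBr2·OEt2 (toluene/Et2O, reflux), the magnesium phenoxide chelate formed protecting the second ortho ether, to give 2.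

**Further compounds**
F1 | step 4 | dimethyl [5,7-bis(benzyloxy)-2-(4-methoxyphenyl)-4-oxo-4H-chromen-3-yl]boronate | COc1ccc(-c2oc3cc(OCc4ccccc4)cc(OCc4ccccc4)c3c(=O)c2B(OC)OC)cc1
F2 | step 4 | 5,7-bis(benzyloxy)-3-hydroxy-2-(4-methoxyphenyl)-4H-chromen-4-one | COc1ccc(-c2oc3cc(OCc4ccccc4)cc(OCc4ccccc4)c3c(=O)c2O)cc1
F3 | step 3 | 2-acetyl-3,5-bis(benzyloxy)phenyl 4-methoxybenzoate | COc1ccc(C(=O)Oc2cc(OCc3ccccc3)cc(OCc3ccccc3)c2C(C)=O)cc1
F4 | step 3 | 1-[2,4-bis(benzyloxy)-6-hydroxyphenyl]-3-(4-methoxyphenyl)propane-1,3-dione | COc1ccc(C(=O)CC(=O)c2c(O)cc(OCc3ccccc3)cc2OCc2ccccc2)cc1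
F5 | step 1 | 1-[2,4,6-tris(benzyloxy)phenyl]ethan-1-one | CC(=O)c1c(OCc2ccccc2)cc(OCc2ccccc2)cc1OCc1ccccc1
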